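**Target:** methyl 4-[(1R,2R)-2-[(2R,3E,5E,10S)-13-bromo-6,10-dimethyltrideca-3,5-dien-12-yn-2-yl]cyclopropyl]butanoate (C2–C13 = side-chain numbering used below).

**Retrosynthetic overview**
1. The bromoalkyne is unveiled last from a C-silyl alkyne; the (3E,5E)-diene is cut at C4–C5 into alkenylboronate 28 (from alkyne 13) and (E)-alkenyl iodide 27 (Suzuki–Miyaura).
2. C2–C3 and C2–cyclopropane are both made by stereospecific 1,2-metallate shifts on boron: Zweifel-type alkynylation of secondary boronate 8, which comes from cyclopropylboronate 3 and a sparteine-lithiated ethyl carbamate (sets C2).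
3. The cyclopropane, the only ring, is formed first by an enantioselective borylcyclopropanation of methyl hex-5-enoate.
4. Iodide 27 comes from (R)-3-bromo-2-methylpropan-1-ol (C10), ethynyltrimethylsilane, oxirane and ethyne, then Zr-catalysed methylalumination/iodination for the (E)-trisubstituted alkene.

Assumption: the SMILES is read as the trans-(1R,2R)-cyclopropane with (2R), (10S) and (3E,5E); all starting materials below are catalogue chemicals.

**Step 1**
Reactants: 1 hex-5-enoic acid
Product: 2 methyl hex-5-enoate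
Conditions: MeOH, H2SO4 (cat.), reflux
Reagents that add atoms: methanol, CO
Why: Fischer esterification driven by excess methanol; no stereocentre is involved.

**Step 2**
Reactants: 2 methyl hex-5-enoate
Product: 3 methyl 4-[(1R,2R)-2-(4,4,5,5-tetramethyl-1,3,2-dioxaborolan-2-yl)cyclopropyl]butanoate
Conditions: Cl2CHBpin (1.5 equiv), Zn (3 equiv), (tBu-OIP)CoBr2 (10 mol %; OIP = oxazoline–iminopyridine ligand), THF, 0 → 23 °C
Reagents that add atoms: (dichloromethyl)boronic acid pinacol ester, ClC(Cl)B1OC(C)(C)C(C)(C)O1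
Why: Proposed new method: zinc reduces the divalent cobalt precatalyst and turns Cl2CHBpin into a cobalt α-boryl carbenoid that adds Simmons–Smith-like to the only (terminal) alkene, the bulky Bpin being forced anti to the alkyl chain (trans ring) while the C1-symmetric ligand pocket fixes the carbenoid so that one alkene face is used and both ring stereocentres arise together as (1R,2R) (ligand antipode chosen accordingly); the closest known reactions are cobalt-catalysed reductive cyclopropanations of alkenes with gem-dihaloalkanes and zinc, including enantioselective transfer of non-stabilised carbenes, and the chromium-mediated trans-selective borylcyclopropanation of terminal alkenes with a diiodomethylboronate, whereas an enantioselective boryl-carbene transfer to an unactivated 1-alkene has not been shown.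

**Step 3**
Reactants: 4 ethanol
Product: 5 ethyl N,N-diisopropylcarbamate
Conditions: iPr2NCOCl, Et3N, CH2Cl2, reflux
Reagents that add atoms: N,N-diisopropylcarbamoyl chloride, CC(C)N(C(C)C)C(Cl)=O
Why: O-carbamoylation (nucleophilic acyl substitution) installs the group that directs α-lithiation and later acts as leaving group; no stereocentre is formed.

**Step 4**
Reactants: 5 ethyl N,N-diisopropylcarbamate; 3 methyl 4-[(1R,2R)-2-(4,4,5,5-tetramethyl-1,3,2-dioxaborolan-2-yl)cyclopropyl]butanoate
Product: 8 methyl 4-[(1R,2S)-2-[(1S)-1-(4,4,5,5-tetramethyl-1,3,2-dioxaborolan-2-yl)ethyl]cyclopropyl]butanoate, via lithiated carbamate 6 (not isolated), via boronate complex 7 (not isolated)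
Conditions: 5 (1.0 equiv), s-BuLi (0.98 equiv), (+)-sparteine, Et2O, −78 °C, 5 h; then 3 (1.05 equiv), −78 °C, 1 h; MgBr2·OEt2, −78 °C → reflux
Reagents that add atoms: none
Why: Lithiation–borylation: sparteine-directed enantioselective deprotonation gives the configurationally stable (R)-carbenoid 6, which is borylated with retention by 3 (kept in slight excess so no free organolithium meets the ester) and then undergoes the MgBr2-promoted stereospecific 1,2-metallate rearrangement, the cyclopropyl carbon migrating from boron to carbon with retention while the carbamate leaves with inversion, so the cyclopropane–C2 bond is formed and C2 is set by reagent control (it becomes the 2R centre of the target).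

**Step 5**
Reactants: 8 methyl 4-[(1R,2S)-2-[(1S)-1-(4,4,5,5-tetramethyl-1,3,2-dioxaborolan-2-yl)ethyl]cyclopropyl]butanoate; 9 bromoethene
Product: 13 methyl 4-[(1R,2R)-2-[(2S)-but-3-yn-2-yl]cyclopropyl]butanoate, via 1-bromoethenyllithium 10 (not isolated), via alkenylboronate complex 11 (not isolated), via bromoalkene 12 (not isolated)
Conditions: 8, 9 (3 equiv), LiN(iPr)2 (2.3 equiv), THF, −78 °C; MeOH, then I2, NaOMe, −78 → 0 °C; crude 12, TBAF·3H2O, DMF, 60 °C
Reagents that add atoms: none
Why: Zweifel-type alkynylation: α-lithiated vinyl bromide made in situ adds to boron, iodine triggers a second 1,2-metallate shift of the secondary carbon (retention) onto the alkene carbon followed by anti elimination of boron and iodide to the 2-bromoalkene, and fluoride-mediated E2 loss of HBr gives the terminal alkyne with C2 untouched (one equivalent of base is allowed for reversible ester enolisation, quenched by MeOH before iodine).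

**Step 6**
Reactants: 14 (R)-3-bromo-2-methylpropan-1-ol; 15 ethynyltrimethylsilane
Product: 18 [(4R)-5-bromo-4-methylpent-1-yn-1-yl]trimethylsilane, via bromo triflate 16 (not isolated), via lithium (trimethylsilyl)acetylide 17 (not isolated)
Conditions: 14, Tf2O, 2,6-lutidine, CH2Cl2, −78 °C; then 15/n-BuLi, THF–DMPU, −78 → −20 °C
Reagents that add atoms: none
Why: Chemoselective SN2 alkynylation: the primary triflate is displaced by the lithium acetylide far faster than the β-branched bromide, and the stereocentre (not a reacting carbon) is carried over from the chiral-pool bromohydrin.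

**Step 7**
Reactants: 18 [(4R)-5-bromo-4-methylpent-1-yn-1-yl]trimethylsilane; 19 oxirane
Product: 21 (4S)-4-methyl-7-(trimethylsilyl)hept-6-yn-1-ol, via Grignard reagent 20 (not isolated)
Conditions: Mg, THF, 45 °C; then 19, CuI (10 mol %), −30 → 0 °C; aq. NH4Cl
Reagents that add atoms: none
Why: Grignard formation and copper-catalysed SN2 opening of oxirane extend the chain by two carbons to the primary alcohol; the silylalkyne and the stereocentre are not touched.

**Step 8**
Reactants: 21 (4S)-4-methyl-7-(trimethylsilyl)hept-6-yn-1-ol; 22 ethyne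
Product: 25 trimethyl[(4S)-4-methylnona-1,8-diyn-1-yl]silane, via silylalkynyl triflate 23 (not isolated), via lithium acetylide 24 (not isolated)
Conditions: 21, Tf2O, 2,6-lutidine, CH2Cl2, −78 °C; then 22/n-BuLi (THF, −78 °C), DMPU, −78 → −25 °C
Reagents that add atoms: none
Why: Triflation and SN2 displacement by monolithium acetylide at low temperature install the terminal alkyne while the C-silyl alkyne stays capped, so the two alkynes are differentiated for the next step.

**Step 9**
Reactants: 25 trimethyl[(4S)-4-methylnona-1,8-diyn-1-yl]silane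
Product: 27 [(4S,8E)-9-iodo-4,8-dimethylnon-8-en-1-yn-1-yl]trimethylsilane, via alkenylalane 26 (not isolated)
Conditions: Me3Al (2.5 equiv), Cp2ZrCl2 (0.25 equiv), ClCH2CH2Cl, 23 °C; then I2, THF, −30 → 0 °C
Reagents that add atoms: trimethylaluminium, C[Al](C)C; iodine, [I][I]
Why: Negishi zirconium-catalysed carboalumination adds Me and Al syn across the terminal alkyne with Al at the terminus (the silyl-capped internal alkyne reacts far more slowly), and iodinolysis with retention gives the (E)-trisubstituted alkenyl iodide.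

**Step 10**
Reactants: 13 methyl 4-[(1R,2R)-2-[(2S)-but-3-yn-2-yl]cyclopropyl]butanoate; 27 [(4S,8E)-9-iodo-4,8-dimethylnon-8-en-1-yn-1-yl]trimethylsilane
Product: 29 methyl 4-[(1R,2R)-2-[(2R,3E,5E,10S)-6,10-dimethyl-13-(trimethylsilyl)trideca-3,5-dien-12-yn-2-yl]cyclopropyl]butanoate, via alkenylboronate 28 (not isolated)
Conditions: 13, HBpin, Cp2Zr(H)Cl (10 mol %), Et3N (10 mol %), CH2Cl2, 40 °C; then 27, PdCl2(dppf) (5 mol %), K3PO4 (aq.), THF, 50 °C
Reagents that add atoms: none
Why: Zirconium-catalysed syn, anti-Markovnikov hydroboration gives the (E)-alkenylboronate and Suzuki–Miyaura coupling with the alkenyl iodide proceeds with retention at both sp2 carbons, giving the (3E,5E)-diene under mild base that spares the methyl ester.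

**Step 11**
Reactants: 29 methyl 4-[(1R,2R)-2-[(2R,3E,5E,10S)-6,10-dimethyl-13-(trimethylsilyl)trideca-3,5-dien-12-yn-2-yl]cyclopropyl]butanoate
Product: 30 methyl 4-[(1R,2R)-2-[(2R,3E,5E,10S)-13-bromo-6,10-dimethyltrideca-3,5-dien-12-yn-2-yl]cyclopropyl]butanoate
Conditions: NBS (1.15 equiv), AgNO3 (20 mol %), acetone, 0 → 23 °C, dark
Reagents that add atoms: N-bromosuccinimide, BrN1C(=O)CCC1=O
Why: Silver-catalysed desilylative bromination: the silver acetylide formed from the alkynylsilane is brominated by NBS faster than the diene reacts, converting C–Si directly into C–Br without touching any stereocentre.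

**Compound list**
1 | hex-5-enoic acid | C=CCCCC(=O)O | starting material
2 | methyl hex-5-enoate | C=CCCCC(=O)OC | intermediate
3 | methyl 4-[(1R,2R)-2-(4,4,5,5-tetramethyl-1,3,2-dioxaborolan-2-yl)cyclopropyl]butanoate | COC(=O)CCC[C@@H]1C[C@H]1B2OC(C)(C)C(C)(C)O2 | intermediate
4 | ethanol | CCO | starting material
5 | ethyl N,N-diisopropylcarbamate | CCOC(=O)N(C(C)C)C(C)C | intermediate
6 | [(1R)-1-(diisopropylcarbamoyloxy)ethyl]lithium, (+)-sparteine complex | CC(C)N(C(C)C)C(=O)O[C@@H](C)[Li] | intermediate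
7 | lithium [(1R)-1-(diisopropylcarbamoyloxy)ethyl][(1R,2R)-2-(4-methoxy-4-oxobutyl)cyclopropyl](pinacolato)borate | COC(=O)CCC[C@@H]1C[C@H]1[B-]2(OC(C)(C)C(C)(C)O2)[C@H](C)OC(=O)N(C(C)C)C(C)C.[Li+] | intermediate
8 | methyl 4-[(1R,2S)-2-[(1S)-1-(4,4,5,5-tetramethyl-1,3,2-dioxaborolan-2-yl)ethyl]cyclopropyl]butanoate | COC(=O)CCC[C@@H]1C[C@H]1[C@H](C)B2OC(C)(C)C(C)(C)O2 | intermediate
9 | bromoethene | C=CBr | starting material
10 | (1-bromoethenyl)lithium | [Li]C(Br)=C | intermediate
11 | lithium (1-bromoethenyl)[(1S)-1-[(1S,2R)-2-(4-methoxy-4-oxobutyl)cyclopropyl]ethyl](pinacolato)borate | COC(=O)CCC[C@@H]1C[C@H]1[C@H](C)[B-]2(OC(C)(C)C(C)(C)O2)C(Br)=C.[Li+] | intermediate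
12 | methyl 4-[(1R,2R)-2-[(2S)-3-bromobut-3-en-2-yl]cyclopropyl]butanoate | COC(=O)CCC[C@@H]1C[C@H]1[C@H](C)C(Br)=C | intermediate
13 | methyl 4-[(1R,2R)-2-[(2S)-but-3-yn-2-yl]cyclopropyl]butanoate | COC(=O)CCC[C@@H]1C[C@H]1[C@H](C)C#C | intermediate
14 | (R)-3-bromo-2-methylpropan-1-ol | BrC[C@H](C)CO | starting material
15 | ethynyltrimethylsilane | C#C[Si](C)(C)C | starting material
16 | (2R)-3-bromo-2-methylpropyl trifluoromethanesulfonate | BrC[C@H](C)COS(=O)(=O)C(F)(F)F | intermediate
17 | lithium (trimethylsilyl)acetylide | [Li]C#C[Si](C)(C)C | intermediate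
18 | [(4R)-5-bromo-4-methylpent-1-yn-1-yl]trimethylsilane | BrC[C@H](C)CC#C[Si](C)(C)C | intermediate
19 | oxirane | C1CO1 | starting material
20 | bromo[(2R)-2-methyl-5-(trimethylsilyl)pent-4-yn-1-yl]magnesium | Br[Mg]C[C@H](C)CC#C[Si](C)(C)C | intermediate
21 | (4S)-4-methyl-7-(trimethylsilyl)hept-6-yn-1-ol | OCCC[C@H](C)CC#C[Si](C)(C)C | intermediate
22 | ethyne | C#C | starting material
23 | (4S)-4-methyl-7-(trimethylsilyl)hept-6-yn-1-yl trifluoromethanesulfonate | FC(F)(F)S(=O)(=O)OCCC[C@H](C)CC#C[Si](C)(C)C | intermediate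
24 | ethynyllithium (lithium acetylide) | [Li]C#C | intermediate
25 | trimethyl[(4S)-4-methylnona-1,8-diyn-1-yl]silane | C#CCCC[C@H](C)CC#C[Si](C)(C)C | intermediate
26 | dimethyl[(1E,6S)-2,6-dimethyl-9-(trimethylsilyl)non-1-en-8-yn-1-yl]alumane | C[Al](C)/C=C(\C)CCC[C@H](C)CC#C[Si](C)(C)C | intermediate
27 | [(4S,8E)-9-iodo-4,8-dimethylnon-8-en-1-yn-1-yl]trimethylsilane | I/C=C(\C)CCC[C@H](C)CC#C[Si](C)(C)C | intermediate
28 | methyl 4-[(1R,2R)-2-[(2R,3E)-4-(4,4,5,5-tetramethyl-1,3,2-dioxaborolan-2-yl)but-3-en-2-yl]cyclopropyl]butanoate | COC(=O)CCC[C@@H]1C[C@H]1[C@H](C)/C=C/B2OC(C)(C)C(C)(C)O2 | intermediate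
29 | methyl 4-[(1R,2R)-2-[(2R,3E,5E,10S)-6,10-dimethyl-13-(trimethylsilyl)trideca-3,5-dien-12-yn-2-yl]cyclopropyl]butanoate | COC(=O)CCC[C@@H]1C[C@H]1[C@H](C)/C=C/C=C(\C)CCC[C@H](C)CC#C[Si](C)(C)C | intermediate
30 | methyl 4-[(1R,2R)-2-[(2R,3E,5E,10S)-13-bromo-6,10-dimethyltrideca-3,5-dien-12-yn-2-yl]cyclopropyl]butanoate | COC(=O)CCC[C@@H]1C[C@H]1[C@H](C)/C=C/C=C(\C)CCC[C@H](C)CC#CBr | target

**Total step count:** 11. **Longest linear sequence:** 6 steps (1 → 2 → 4 → 5 → 10 → 11, or equally 6 → 7 → 8 → 9 → 10 → 11).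

**Three steps most likely to fail**

Step 2 (the proposed borylcyclopropanation): enantio-induction on an unactivated 1-alkene and clean boryl-carbene transfer are unproven. The fallback uses known chemistry only, sets out from 2 and comes back at 3. Cross-metathesis of 2 with (Z)-but-2-ene-1,4-diol (second-generation Grubbs catalyst, RuCl2(H2IMes)(PCy3)(=CHPh)) gives methyl (5E)-7-hydroxyhept-5-enoate F1. Charette asymmetric Simmons–Smith cyclopropanation (Et2Zn, CH2I2, (4S,5S)-2-butyl-N,N,N',N'-tetramethyl-1,3,2-dioxaborolane-4,5-dicarboxamide) gives methyl 4-[(1R,2R)-2-(hydroxymethyl)cyclopropyl]butanoate F2. TEMPO/PhI(OAc)2 oxidation gives (1R,2R)-2-(4-methoxy-4-oxobutyl)cyclopropane-1-carboxylic acid F3, and DIC with N-hydroxyphthalimide gives 1,3-dioxoisoindolin-2-yl (1R,2R)-2-(4-methoxy-4-oxobutyl)cyclopropane-1-carboxylate F4. Photochemical decarboxylative borylation (bis(catecholato)diboron, DMAc, blue light; then pinacol, Et3N) returns 3; the rapidly inverting cyclopropyl radical is borylated anti to the side chain, and any cis isomer is removed by chromatography.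

Step 4 (lithiation–borylation): the ester may be attacked by the organolithium, and the cyclopropyl shift from the carbamate-derived complex may be slow. The fallback replaces the chiral carbenoid by auxiliary-controlled Matteson homologation, sets out from 3 and comes back at 13. NaIO4/NH4OAc cleaves the pinacol ester to [(1R,2R)-2-(4-methoxy-4-oxobutyl)cyclopropyl]boronic acid F5. Condensation with (1R,2R)-1,2-dicyclohexylethane-1,2-diol gives methyl 4-[(1R,2R)-2-[(4R,5R)-4,5-dicyclohexyl-1,3,2-dioxaborolan-2-yl]cyclopropyl]butanoate F6. Preformed LiCHCl2 (−100 °C) with ZnCl2 gives, by a first 1,2-shift, methyl 4-[(1R,2R)-2-[(S)-chloro[(4R,5R)-4,5-dicyclohexyl-1,3,2-dioxaborolan-2-yl]methyl]cyclopropyl]butanoate F7. MeMgBr (1.0 equiv, −78 °C) displaces chloride with inversion in a second 1,2-shift to give methyl 4-[(1R,2S)-2-[(1S)-1-[(4R,5R)-4,5-dicyclohexyl-1,3,2-dioxaborolan-2-yl]ethyl]cyclopropyl]butanoate F8, which is taken through the conditions of step 5 to 13.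

Step 5 (alkynylation next to an enolisable ester): LiN(iPr)2 has to lithiate bromoethene while the ester sits as its enolate, and the fluoride elimination must not hydrolyse the ester. The fallback avoids the alkyne altogether, sets out from 8 and comes back at 28. Zweifel vinylation (vinyllithium from 9 and t-BuLi, 1.2 equiv, −78 °C; I2, NaOMe, MeOH) gives methyl 4-[(1R,2R)-2-[(2R)-but-3-en-2-yl]cyclopropyl]butanoate F9. Cross-metathesis with vinylboronic acid pinacol ester (second-generation Grubbs catalyst, RuCl2(H2IMes)(PCy3)(=CHPh), CH2Cl2, 40 °C) gives the (E)-alkenylboronate 28, now isolated, which enters the Suzuki stage of step 10.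

**Further compounds**
F1 | step 2 | methyl (5E)-7-hydroxyhept-5-enoate | COC(=O)CCC/C=C/CO
F2 | step 2 | methyl 4-[(1R,2R)-2-(hydroxymethyl)cyclopropyl]butanoate | COC(=O)CCC[C@@H]1C[C@H]1CO
F3 | step 2 | (1R,2R)-2-(4-methoxy-4-oxobutyl)cyclopropane-1-carboxylic acid | COC(=O)CCC[C@@H]1C[C@H]1C(=O)O
F4 | step 2 | 1,3-dioxoisoindolin-2-yl (1R,2R)-2-(4-methoxy-4-oxobutyl)cyclopropane-1-carboxylate | COC(=O)CCC[C@@H]1C[C@H]1C(=O)ON1C(=O)c2ccccc2C1=O
F5 | step 4 | [(1R,2R)-2-(4-methoxy-4-oxobutyl)cyclopropyl]boronic acid | COC(=O)CCC[C@@H]1C[C@H]1B(O)O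
F6 | step 4 | methyl 4-[(1R,2R)-2-[(4R,5R)-4,5-dicyclohexyl-1,3,2-dioxaborolan-2-yl]cyclopropyl]butanoate | COC(=O)CCC[C@@H]1C[C@H]1B2O[C@H](C3CCCCC3)[C@@H](C3CCCCC3)O2
F7 | step 4 | methyl 4-[(1R,2R)-2-[(S)-chloro[(4R,5R)-4,5-dicyclohexyl-1,3,2-dioxaborolan-2-yl]methyl]cyclopropyl]butanoate | COC(=O)CCC[C@@H]1C[C@H]1[C@@H](Cl)B2O[C@H](C3CCCCC3)[C@@H](C3CCCCC3)O2
F8 | step 4 | methyl 4-[(1R,2S)-2-[(1S)-1-[(4R,5R)-4,5-dicyclohexyl-1,3,2-dioxaborolan-2-yl]ethyl]cyclopropyl]butanoate | COC(=O)CCC[C@@H]1C[C@H]1[C@H](C)B2O[C@H](C3CCCCC3)[C@@H](C3CCCCC3)O2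
F9 | step 5 | methyl 4-[(1R,2R)-2-[(2R)-but-3-en-2-yl]cyclopropyl]butanoate | COC(=O)CCC[C@@H]1C[C@H]1[C@H](C)C=C
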